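The numbers in the tables stem from a simulated flask with constants of no real substance, and the scatter is random.

We ask what share of isomer of the product, counted against isomer plus target, stands in a flask charged with equal amounts of substrate and other conformer, at three times.

the same everywhere: substrate 0.10 M
- Monday's: partner 0.10 M; other conformer 0.10 M; run made earlier
- Tuesday's: partner 0.15 M; other conformer 0.10 M; run made earlier
- flask: partner 0.200 M; other conformer 0.100 M; time 1.5 h

- Monday's (time / min: isomer of the product / %, target / %, substrate / %): 12.0: 29.1, 0.7, 23.6; 25.0: 27.9, 0.2, 22.0; 40.0: 29.1, 0, 20.8; 50.0: 29.1, 0, 19.6; 60.0: 27.9, 0, 20.0; 80.0: 28.7, 0, 17.5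
- Tuesday's (time / min: isomer of the product / %, target / %, substrate / %): 5.00: 36.3, 5.1, 20.9; 15.0: 38.9, 1.1, 12.4; 25.0: 38.4, 1.2, 10.2; 40.0: 39.4, 0, 9.6; 60.0: 39.2, 0.4, 9.4; 80.0: 39.2, 0, 8.7

(scatter of a reading: 0.5 percentage points)

* share of isomer of the product in isomer of the product plus target at 3.0 s
* share of isomer of the product in isomer of the product plus target at 2.0 min
* share of isomer of the product in isomer of the product plus target at 1.5 h
* which of isomer of the product and target there is more of at 1.5 h



The zero of our scale is the symmetric case: if both conformers took partner equally fast, equal charges would give a share of 50.0%. Tuesday's first reading, at 5.00 min, brackets the real start. Tuesday's target is already fading by then, from 5.1% to 1.1% at 15.0 min, so we take the share read there, 87.7%, as a ceiling. For a floor, let all lost substrate, 29.1% of the charge, count as target made: that gives 55.5%.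

The same count fails on Monday: at 12.0 min, isomer plus lost substrate comes to 55.5%, more than the 50.0% that partner supplied. So we suppose that each target lost takes one further substrate with it. Target made on Tuesday is then 17.1%, and the share so far is 68.0%. On this supposition it is a better floor, since on Tuesday the other conformer left, 13.7%, is less than the substrate left, 20.9%, which lowers the later ratio.

Tighter still, we take both reactions as first order in partner, so the logarithms of the fractions remaining stand in the ratio of their rate constants, with the substrate's logarithm scaled by the part of its loss that went through partner. This gives 50.0% as the charge and 2.53 as the ratio. It is a reading, with the readings' scatter: the selectivity factor, the other conformer's rate constant with partner over the substrate's. Partner cancels, so at 3.0 s, far before that first reading, we expect 71.6%. At 2.0 min we expect a share between this and the ceiling. Tuesday's target went from 5.1% to 0% by 80.0 min; if the flask follows that run, we expect isomer far ahead at 1.5 h.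

The forecast gave 57%, 63% and 99.5%, with isomer of the product ahead, holding that “the other conformer reacts about 1.3 times faster”; its first value lies inside the wide bracket but under our floor.

The flask gives 71.6%, 77.2% and 98.2%, with isomer at 46.9% and target at 0.880% at 1.5 h.

    substrate + partner → target (k = 0.0290 M⁻¹ s⁻¹)
    partner → decomposed reagent (k = 0.00160 s⁻¹)
    substrate ⇌ other conformer (K = 3.50, k = 8.90 × 10⁻⁵ s⁻¹)
    partner + other conformer → isomer of the product (k = 0.0730 M⁻¹ s⁻¹)
    substrate + target → side product (k = 0.110 M⁻¹ s⁻¹)

Our factor 2.53 on this flask's equal charges gave 71.6%, and the flask stood at 71.6% at 3.0 s. Now take the neighbouring flask with 0.040 M of other conformer and everything else as charged here. The same factor on that charge gives 50.3% for the start. That flask stood at 50.3% at 3.0 s, and at 72.9% at 1.5 h, with isomer at 29.4% and target at 10.9%.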